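**Retrosynthetic overview**
1. Target 12 ⇐ global O‑demethylation of pentamethyl ether 11.
2. 11 ⇐ Heck coupling of aryl bromide 9 with 3,5‑dimethoxystyrene 10, so the stilbene arm goes on after the heterocycle exists.
3. 9 ⇐ key C2–O bond: chiral‑acid‑catalysed enantioselective isomerising cyclisation of the achiral triarylethylene 7 through p‑quinone methide 8. This forms the dihydrofuran ring, the only ring made in the route, and sets both stereocentres.
4. 7 ⇐ iodide‑selective Heck arylation of 1,1‑diarylethylene 5 with 4‑iodo‑2‑methoxyphenol 6.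
5. 5 ⇐ 5′‑bromo‑2′‑hydroxyacetophenone 1 plus the Grignard reagent from 1‑bromo‑3,5‑dimethoxybenzene 2, then dehydration.

**Assumptions**
- Compounds 6 and 10 are bought as catalogue chemicals.
- The sense of induction of the new step cannot be predicted. The catalyst enantiomer that gives (2S,3S)‑9 is used; both antipodes are equally available.

**Step 1**
Reactants: 1 1‑(5‑bromo‑2‑hydroxyphenyl)ethan‑1‑one; 2 1‑bromo‑3,5‑dimethoxybenzene
Product: 5 4‑bromo‑2‑[1‑(3,5‑dimethoxyphenyl)ethenyl]phenol, via arylmagnesium bromide 3 (not isolated), via tertiary alcohol 4 (not isolated)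
Conditions: Mg, THF, reflux (2 → 3, 2.3 equiv); then 1, THF, 0 °C → rt; 1 M HCl; then p‑TsOH·H2O (5 mol %), PhMe, 40 °C
Reagents that add atoms: none
Why: Grignard addition to the ketone (one equivalent is spent on the phenol; ArMgBr does not exchange with ArBr at 0 °C) followed by acid‑catalysed E1 dehydration of the dibenzylic tertiary alcohol, whose only β‑hydrogens are on CH3, gives the 1,1‑diarylethylene; no stereocentre is carried forward.

**Step 2**
Reactants: 5 4‑bromo‑2‑[1‑(3,5‑dimethoxyphenyl)ethenyl]phenol; 6 4‑iodo‑2‑methoxyphenol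
Product: 7 4‑bromo‑2‑[1‑(3,5‑dimethoxyphenyl)‑2‑(4‑hydroxy‑3‑methoxyphenyl)ethenyl]phenol (E/Z mixture)
Conditions: Pd(OAc)2 (5 mol %), n‑Bu4NCl (1 equiv), NaHCO3 (2.5 equiv), DMF, 95 °C, Ar
Reagents that add atoms: none
Why: Mizoroki–Heck reaction under ligand‑free Jeffery conditions, where ArI reacts and the electron‑rich ArBr does not; the aryl group adds to the CH2 terminus and the only possible β‑hydride elimination gives the triarylethylene, whose E/Z ratio is irrelevant because step 3 destroys the alkene geometry.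

**Step 3**
Reactants: 7 4‑bromo‑2‑[1‑(3,5‑dimethoxyphenyl)‑2‑(4‑hydroxy‑3‑methoxyphenyl)ethenyl]phenol
Product: 9 4‑[(2S,3S)‑5‑bromo‑3‑(3,5‑dimethoxyphenyl)‑2,3‑dihydro‑1‑benzofuran‑2‑yl]‑2‑methoxyphenol, via p‑quinone methide 8 (not isolated)
Conditions: 3,3′‑bis(2,4,6‑triisopropylphenyl)‑BINOL N‑triflylphosphoramide (5 mol %, enantiomer chosen for the configuration of 9), PhMe/CH2Cl2 4:1 (0.02 M), 5 Å MS, −30 °C, Ar
Reagents that add atoms: none
Why: Proposed new method: a catalytic enantioselective isomerising oxa‑1,6‑cyclisation, in net terms an asymmetric 5‑endo hydroalkoxylation of a 4‑hydroxy‑triarylethylene. The confined chiral acid, hydrogen‑bonded to the ring‑A phenol, protonates C3 of the electron‑rich 4‑hydroxystyrene unit on one face and so sets C3 in the ion‑paired p‑quinone methide 8. The neighbouring phenol then adds 5‑exo to C2 anti to the C3 aryl group, which forms the C2–O bond, restores aromaticity and sets C2 trans by substrate control. The E and Z isomers of 7 converge because reversible protonation at C2 (the o‑quinone methide tautomer, which has no productive exit) scrambles the alkene geometry and both isomers give the same 8. The closest known reaction types are chiral phosphoric acid or N‑triflylphosphoramide generation of o‑ and p‑quinone methides from hydroxystyrenes by protonation with enantioselective nucleophile capture, confined‑acid asymmetric intramolecular hydroalkoxylation of alkenes, and the racemic quinone‑methide ring closure that gives trans‑dihydrobenzofurans in stilbene dimer biosynthesis.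

**Step 4**
Reactants: 9 4‑[(2S,3S)‑5‑bromo‑3‑(3,5‑dimethoxyphenyl)‑2,3‑dihydro‑1‑benzofuran‑2‑yl]‑2‑methoxyphenol; 10 1‑ethenyl‑3,5‑dimethoxybenzene
Product: 11 4‑[(2S,3S)‑3‑(3,5‑dimethoxyphenyl)‑5‑[(E)‑2‑(3,5‑dimethoxyphenyl)ethenyl]‑2,3‑dihydro‑1‑benzofuran‑2‑yl]‑2‑methoxyphenol
Conditions: Pd2(dba)3 (2.5 mol %), [HP(t‑Bu)3]BF4 (10 mol %), Cy2NMe (2.2 equiv), 1,4‑dioxane, rt → 40 °C
Reagents that add atoms: none
Why: Mizoroki–Heck coupling with Pd/P(t‑Bu)3 and an amine base, which couples electron‑rich aryl bromides with styrenes near room temperature and gives the E‑stilbene, while the mild, weakly basic conditions leave the C2/C3 stereocentres alone.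

**Step 5**
Reactants: 11 4‑[(2S,3S)‑3‑(3,5‑dimethoxyphenyl)‑5‑[(E)‑2‑(3,5‑dimethoxyphenyl)ethenyl]‑2,3‑dihydro‑1‑benzofuran‑2‑yl]‑2‑methoxyphenol
Product: 12 4‑[(2S,3S)‑3‑(3,5‑dihydroxyphenyl)‑5‑[(E)‑2‑(3,5‑dihydroxyphenyl)ethenyl]‑2,3‑dihydro‑1‑benzofuran‑2‑yl]benzene‑1,2‑diol
Conditions: BBr3 (10 equiv), CH2Cl2, −78 → 0 °C; cold sat. aq. NaHCO3
Reagents that add atoms: none
Why: Lewis‑acid aryl methyl ether cleavage (O→B coordination, then bromide SN2 at the methyl group) removes all five methyl groups without breaking a bond at C2 or C3 and leaves the E‑alkene in place; low temperature and a buffered quench limit acid‑induced ring opening.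

**Compound list**
1 | 1‑(5‑bromo‑2‑hydroxyphenyl)ethan‑1‑one | CC(=O)c1cc(Br)ccc1O | starting material
2 | 1‑bromo‑3,5‑dimethoxybenzene | COc1cc(Br)cc(OC)c1 | starting material
3 | (3,5‑dimethoxyphenyl)magnesium bromide | COc1cc([Mg]Br)cc(OC)c1 | intermediate
4 | rac‑4‑bromo‑2‑[1‑(3,5‑dimethoxyphenyl)‑1‑hydroxyethyl]phenol | CC(O)(c1cc(OC)cc(OC)c1)c1cc(Br)ccc1O | intermediate
5 | 4‑bromo‑2‑[1‑(3,5‑dimethoxyphenyl)ethenyl]phenol | C=C(c1cc(OC)cc(OC)c1)c1cc(Br)ccc1O | intermediate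
6 | 4‑iodo‑2‑methoxyphenol | COc1cc(I)ccc1O | starting material
7 | 4‑bromo‑2‑[1‑(3,5‑dimethoxyphenyl)‑2‑(4‑hydroxy‑3‑methoxyphenyl)ethenyl]phenol (E/Z mixture) | COc1cc(cc(OC)c1)C(=Cc1ccc(O)c(OC)c1)c1cc(Br)ccc1O | intermediate
8 | 4‑[(2S)‑2‑(5‑bromo‑2‑hydroxyphenyl)‑2‑(3,5‑dimethoxyphenyl)ethylidene]‑2‑methoxycyclohexa‑2,5‑dien‑1‑one | O=C1C(OC)=CC(=C[C@@H](c2cc(OC)cc(OC)c2)c2cc(Br)ccc2O)C=C1 | intermediate
9 | 4‑[(2S,3S)‑5‑bromo‑3‑(3,5‑dimethoxyphenyl)‑2,3‑dihydro‑1‑benzofuran‑2‑yl]‑2‑methoxyphenol | Brc1ccc2c(c1)[C@H](c1cc(OC)cc(OC)c1)[C@@H](c1ccc(O)c(OC)c1)O2 | intermediate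
10 | 1‑ethenyl‑3,5‑dimethoxybenzene (3,5‑dimethoxystyrene) | C=Cc1cc(OC)cc(OC)c1 | starting material
11 | 4‑[(2S,3S)‑3‑(3,5‑dimethoxyphenyl)‑5‑[(E)‑2‑(3,5‑dimethoxyphenyl)ethenyl]‑2,3‑dihydro‑1‑benzofuran‑2‑yl]‑2‑methoxyphenol | COc1cc(OC)cc(/C=C/c2ccc3c(c2)[C@H](c2cc(OC)cc(OC)c2)[C@@H](c2ccc(O)c(OC)c2)O3)c1 | intermediate
12 | 4‑[(2S,3S)‑3‑(3,5‑dihydroxyphenyl)‑5‑[(E)‑2‑(3,5‑dihydroxyphenyl)ethenyl]‑2,3‑dihydro‑1‑benzofuran‑2‑yl]benzene‑1,2‑diol | Oc1cc(O)cc(/C=C/c2ccc3c(c2)[C@H](c2cc(O)cc(O)c2)[C@@H](c2ccc(O)c(O)c2)O3)c1 | target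

**Totals**
Total step count: 5. Longest linear sequence: 5 steps (1/2 → 5 → 7 → 9 → 11 → 12).

**Steps most likely to fail, with fallbacks**

Step 3 (the proposed new reaction). The risks are insufficient enantioselectivity, different selectivity from the E and Z isomers, and loss of ee through acid‑induced reopening of 9 to the quinone methide and alkene. The fallback uses known chemistry, sets out from 7 and comes back at 9. Compound 7 is closed with an achiral acid (diphenyl phosphate 10 mol % or TsOH 5 mol %, CH2Cl2, 0 °C → rt), an ordinary acid‑catalysed addition of a phenol to an electron‑rich styrene, which gives the racemic trans‑dihydrobenzofuran. That racemate is a 1:1 mixture of 9 and its mirror image 4‑[(2R,3R)‑5‑bromo‑3‑(3,5‑dimethoxyphenyl)‑2,3‑dihydro‑1‑benzofuran‑2‑yl]‑2‑methoxyphenol F1. The two are separated by preparative chiral SFC on an amylose phase, and 9 goes on to step 4.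

Step 5 (five‑fold demethylation of an acid‑labile 2‑(4‑hydroxyaryl)dihydrobenzofuran). The risks are C2–O ring opening with epimerisation or racemisation, and incomplete cleavage. The fallback reorders the endgame so that no stereocentre meets BBr3; it sets out from 7 and comes back at 12. Compound 7 is coupled with 10 under the step 4 conditions to give 2‑[1‑(3,5‑dimethoxyphenyl)‑2‑(4‑hydroxy‑3‑methoxyphenyl)ethenyl]‑4‑[(E)‑2‑(3,5‑dimethoxyphenyl)ethenyl]phenol F2. This achiral compound is demethylated with BBr3 (CH2Cl2, −78 → 0 °C, bicarbonate quench) to 4‑[2‑(3,5‑dihydroxyphenyl)‑2‑{5‑[(E)‑2‑(3,5‑dihydroxyphenyl)ethenyl]‑2‑hydroxyphenyl}ethenyl]benzene‑1,2‑diol F3. F3 is then closed as the last operation with the step 3 catalyst (in the enantiomer that leads to the 2S,3S series; EtOAc/CH2Cl2, −20 °C) to give 12 directly. This fallback still depends on the new cyclisation, now on an unprotected polyphenol.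

Step 2 (Heck arylation of a hindered 1,1‑diarylethylene with free phenols present and an Ar–Br to be spared). The risks are low conversion and oligomers from Ar–Br activation. The fallback replaces the Heck reaction with an olefination; it sets out from 3 and comes back at 7. Grignard reagent 3 (2.2 equiv) is added to 5‑bromo‑2‑hydroxybenzaldehyde (THF, 0 °C) to give rac‑4‑bromo‑2‑[(3,5‑dimethoxyphenyl)(hydroxy)methyl]phenol F4. Heating F4 with P(OEt)3 (PhMe, 110 °C; o‑quinone methide phospha‑Michael addition, then dealkylation) gives rac‑diethyl [(5‑bromo‑2‑hydroxyphenyl)(3,5‑dimethoxyphenyl)methyl]phosphonate F5. Horner–Wadsworth–Emmons reaction of F5 with 4‑[(tert‑butyldimethylsilyl)oxy]‑3‑methoxybenzaldehyde (t‑BuOK 2.2 equiv, THF, 0 °C → rt) gives 4‑bromo‑2‑[2‑{4‑[(tert‑butyldimethylsilyl)oxy]‑3‑methoxyphenyl}‑1‑(3,5‑dimethoxyphenyl)ethenyl]phenol F6 as an E/Z mixture. TBAF (THF, 0 °C) then releases 7.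

**Further compounds**
F1 | step 3 | 4‑[(2R,3R)‑5‑bromo‑3‑(3,5‑dimethoxyphenyl)‑2,3‑dihydro‑1‑benzofuran‑2‑yl]‑2‑methoxyphenol | Brc1ccc2c(c1)[C@@H](c1cc(OC)cc(OC)c1)[C@H](c1ccc(O)c(OC)c1)O2
F2 | step 5 | 2‑[1‑(3,5‑dimethoxyphenyl)‑2‑(4‑hydroxy‑3‑methoxyphenyl)ethenyl]‑4‑[(E)‑2‑(3,5‑dimethoxyphenyl)ethenyl]phenol (E/Z at the triaryl alkene) | COc1cc(OC)cc(/C=C/c2ccc(O)c(c2)C(=Cc2ccc(O)c(OC)c2)c2cc(OC)cc(OC)c2)c1
F3 | step 5 | 4‑[2‑(3,5‑dihydroxyphenyl)‑2‑{5‑[(E)‑2‑(3,5‑dihydroxyphenyl)ethenyl]‑2‑hydroxyphenyl}ethenyl]benzene‑1,2‑diol (E/Z at the triaryl alkene) | Oc1cc(O)cc(/C=C/c2ccc(O)c(c2)C(=Cc2ccc(O)c(O)c2)c2cc(O)cc(O)c2)c1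
F4 | step 2 | rac‑4‑bromo‑2‑[(3,5‑dimethoxyphenyl)(hydroxy)methyl]phenol | COc1cc(cc(OC)c1)C(O)c1cc(Br)ccc1O
F5 | step 2 | rac‑diethyl [(5‑bromo‑2‑hydroxyphenyl)(3,5‑dimethoxyphenyl)methyl]phosphonate | CCOP(=O)(OCC)C(c1cc(OC)cc(OC)c1)c1cc(Br)ccc1O
F6 | step 2 | 4‑bromo‑2‑[2‑{4‑[(tert‑butyldimethylsilyl)oxy]‑3‑methoxyphenyl}‑1‑(3,5‑dimethoxyphenyl)ethenyl]phenol (E/Z mixture) | COc1cc(cc(OC)c1)C(=Cc1ccc(O[Si](C)(C)C(C)(C)C)c(OC)c1)c1cc(Br)ccc1O
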